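**Retrosynthetic overview**

1. The C6 acetate is put on last. The C12–C13 bond comes from hydroboration and B-alkyl Suzuki coupling of the 9-vinyl carbinol 18 with 3-bromofuran-2(5H)-one (19), so the butenolide ring enters intact.
2. The C9 carbinol comes from α-face epoxidation of the C9 exocyclic alkene 15 and one-carbon ylide homologation (16 to 18). Alkene 15 comes from C9 ketone 14, the Nef product of nitro alcohol 12, and the 6β-OH comes from α-face hydride addition to ketone 11.
3. Key disconnection: C5–C10 and C8–C9. This opens ring A and ring B together and leads to the acyclic nitro dienone 8. Forward, ring A closes first (C5–C10) and ring B second (C8–C9) in one amine-catalysed enamine/iminium double Michael reaction, a formal intramolecular [4+2].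
4. Enabling feature: ring B (C5–C10) carries oxygen on C6 and C9 in a 1,4 relation. C6/C7/C8 can therefore be an enone with C5 as its only enolisable α' carbon (C4 is quaternary), and C9/C10 a nitroalkene with C9 as a latent ketone. C5 and C8 each sit next to one of these carbonyl carbons and can be equilibrated, so only C10 must be set by the catalyst.
5. Precursor 8 is made in three steps from 5-bromo-2-methylpent-1-ene (1), mesityl oxide (2) and acetaldehyde.

Key step: step 4

Remark on numbering: bicyclic compounds carry labdane numbers (ring A = C1–C5 and C10; ring B = C5–C10; methyl groups on C4 (two), C8 and C10; side chain C11–C16). α is the face of H-5 and β the face of the C10 methyl group.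

Remark on the chemistry: the catalyst of step 4 is used as the enantiomer that delivers the 10S series.

**Route**

Step 1
Reactants: 1 5-bromo-2-methylpent-1-ene; 2 4-methylpent-3-en-2-one (mesityl oxide)
Product: 4 4,4,8-trimethylnon-8-en-2-one, via Grignard reagent 3 (not isolated)
Conditions: Mg, THF, 40 °C; then CuBr·SMe2 (5 mol %), 2, THF, −30 → 0 °C; 1 M HCl
Reagents that add atoms: none
Why: Copper-catalysed conjugate addition of a primary alkyl Grignard reagent to the β,β-disubstituted enone should build the quaternary C4; no stereocentre is formed.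

Step 2
Reactants: 4 4,4,8-trimethylnon-8-en-2-one
Product: 7 (E)-6,6,10-trimethylundeca-2,10-dien-4-one, via lithium aldolate 5 (not isolated), via mesylate 6 (not isolated)
Conditions: LDA, THF, −78 °C; MeCHO, −78 °C; MsCl, −78 → 0 °C; DBU, 0 °C → rt
Reagents that add atoms: acetaldehyde, CC=O
Why: Kinetic deprotonation should take the methyl group and not the neopentyl CH2, and aldol addition followed by mesylation and E1cB elimination (aldol condensation) should give the more stable (E)-enone.

Step 3
Reactants: 7 (E)-6,6,10-trimethylundeca-2,10-dien-4-one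
Product: 8 (2E,10E)-6,6,10-trimethyl-11-nitroundeca-2,10-dien-4-one
Conditions: AgNO2 (3 equiv), TEMPO (0.4 equiv), 4 Å MS, ClCH2CH2Cl, 70 °C; (E)-isomer isolated by chromatography
Reagents that add atoms: silver nitrite, [Ag+].[O-]N=O
Why: In this radical nitration–elimination of an alkene the electrophilic NO2 radical should add to the CH2 end of the electron-rich 1,1-disubstituted alkene and not to the electron-poor enone, and TEMPO-mediated loss of the hydrogen next to nitrogen should give the conjugated nitroalkene with nitro trans to the chain as the main isomer.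

Step 4
Reactants: 8 (2E,10E)-6,6,10-trimethyl-11-nitroundeca-2,10-dien-4-one
Product: 11 4,4,8α,10β-tetramethyl-9β-nitro-trans-decalin-6-one (5S,10S), via dienamine 9 (not isolated), via iminium nitronate 10 (not isolated)
Conditions: 1-(trans-2-aminocyclohexyl)-3-[3,5-bis(trifluoromethyl)phenyl]thiourea (20 mol %, enantiomer giving the 10S product), PhCO2H (20 mol %), toluene (0.02 M), 40 °C; then p-TsOH·H2O (30 mol %), 60 °C
Reagents that add atoms: none
Why: Proposed new method: the primary amine of the catalyst should condense with the C6 ketone to the cross-conjugated dienamine 9 (C5=C6–C7=C8), whose C5 adds to C10 of the thiourea-bound nitroalkene to give the iminium nitronate 10, after which the nitronate carbon C9 adds to C8 of the unsaturated iminium ion and hydrolysis returns the catalyst; the closest known reaction type is the primary-amine-catalysed enamine/iminium double Michael reaction (formal Diels–Alder reaction) of acyclic enones with nitroalkenes, which has not been run intramolecularly on a β,β-disubstituted nitroalkene. Ring A closes 6-exo-trig (C5 onto C10 through a chair made by the C1–C4 tether) and ring B closes 6-endo-trig (C9 onto C8 of the iminium ion). The quaternary C10 (S) is the only centre that must come from the catalyst: the thiourea holds the nitro group by two hydrogen bonds next to the enamine, so that C5 should reach only one face of C10. C5 is formed in the same chair transition state and is then brought to the trans ring fusion (5α-H) by acid-catalysed enolisation of the C6 ketone, while C8 and C9 are formed in the ring-B closure but need no control, because C9 becomes a ketone in step 6 and C8 is equilibrated there. The step needs face selectivity at C10 and enamine formation towards C5: the first rests on the bifunctional catalyst and the single (E) geometry of the nitroalkene, the second on the fact that only the C5 enamine can reach C10 through a six-membered transition state, all other donor–acceptor pairs closing rings of four or of eight or more atoms.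

Step 5
Reactants: 11 4,4,8α,10β-tetramethyl-9β-nitro-trans-decalin-6-one
Product: 12 4,4,8α,10β-tetramethyl-9β-nitro-trans-decalin-6β-ol
Conditions: NaBH4, MeOH, 0 °C
Reagents that add atoms: none
Why: In this borohydride reduction hydride should attack C6 from the α face, because the β face is covered by the axial methyl groups on C4 and C10, which sets the axial 6β-OH; the nitro group is inert.

Step 6
Reactants: 12 4,4,8α,10β-tetramethyl-9β-nitro-trans-decalin-6β-ol
Product: 14 6β-hydroxy-4,4,8α,10β-tetramethyl-trans-decalin-9-one, via sodium nitronate 13 (not isolated)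
Conditions: NaOMe (2 equiv), MeOH, 0 °C; O3/O2, −78 °C; N2 purge, then rt; pH 7 buffer
Reagents that add atoms: ozone, [O-][O+]=O
Why: In this ozonolytic Nef reaction the nitronate C=N bond should be cleaved to the C9 ketone without touching the alcohol, and the remaining methoxide should then equilibrate C8 through the C9 enolate to the equatorial 8α-methyl epimer, since the 8β epimer suffers a syn-diaxial contact with the C10 methyl group.

Step 7
Reactants: 14 6β-hydroxy-4,4,8α,10β-tetramethyl-trans-decalin-9-one
Product: 15 4,4,8α,10β-tetramethyl-9-methylene-trans-decalin-6β-ol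
Conditions: Ph3PCH3Br, KOtBu, toluene, 90 °C
Reagents that add atoms: methyltriphenylphosphonium bromide, C[P+](c1ccccc1)(c1ccccc1)c1ccccc1.[Br-]
Why: Wittig methylenation under the forcing conditions used for hindered ketones should give the exocyclic alkene, and C8 stays in its thermodynamic configuration under the basic conditions.

Step 8
Reactants: 15 4,4,8α,10β-tetramethyl-9-methylene-trans-decalin-6β-ol
Product: 16 9α,11-epoxy-4,4,8α,10β-tetramethyl-9β-methyl-trans-decalin-6β-ol (spiro-oxirane on C9)
Conditions: mCPBA, NaHCO3, CH2Cl2, 0 °C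
Reagents that add atoms: 3-chloroperoxybenzoic acid (mCPBA), OOC(=O)c1cccc(Cl)c1
Why: In this Prilezhaev epoxidation the peracid should reach the exocyclic alkene from the α face, anti to the axial C10 methyl group, which places oxygen α (axial) and C11 β (equatorial) on C9 as in the target.

Step 9
Reactants: 16 9α,11-epoxy-4,4,8α,10β-tetramethyl-9β-methyl-trans-decalin-6β-ol
Product: 18 4,4,8α,10β-tetramethyl-9β-vinyl-trans-decalin-6β,9α-diol, via sulfonium betaine 17 (not isolated)
Conditions: Me3SI, n-BuLi, THF, −10 °C → rt
Reagents that add atoms: trimethylsulfonium iodide, C[S+](C)C.[I-]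
Why: In this one-carbon homologation of an epoxide to an allylic alcohol dimethylsulfonium methylide should open the oxirane at its CH2 carbon (C11) and base should then eliminate dimethyl sulfide from the betaine, so the C9–O bond and its configuration are not touched.

Step 10
Reactants: 18 4,4,8α,10β-tetramethyl-9β-vinyl-trans-decalin-6β,9α-diol; 19 3-bromofuran-2(5H)-one
Product: 21 6β,9α-dihydroxylabd-13-en-16,15-olide, via alkylborane 20 (not isolated)
Conditions: 9-BBN (excess), THF, 0 °C → rt; then 19, PdCl2(dppf) (5 mol %), K3PO4 (aq), DMF, 50 °C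
Reagents that add atoms: none
Why: Anti-Markovnikov hydroboration of the vinyl group followed by B-alkyl Suzuki–Miyaura coupling with the α-bromobutenolide should form the C12–C13 bond; no stereocentre is touched.

Step 11
Reactants: 21 6β,9α-dihydroxylabd-13-en-16,15-olide
Product: 22 6β-acetoxy-9α-hydroxylabd-13-en-16,15-olide
Conditions: Ac2O, DMAP, pyridine, rt
Reagents that add atoms: acetic anhydride, CC(=O)OC(C)=O
Why: DMAP-catalysed acylation should take the secondary 6β-OH, while the tertiary 9α-OH between two fully substituted carbons should not react.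

**Compound list**

1 | 5-bromo-2-methylpent-1-ene | C=C(C)CCCBr | starting material
2 | 4-methylpent-3-en-2-one (mesityl oxide) | CC(C)=CC(C)=O | starting material
3 | (4-methylpent-4-en-1-yl)magnesium bromide | C=C(C)CCC[Mg]Br | intermediate (not isolated)
4 | 4,4,8-trimethylnon-8-en-2-one | CC(=O)CC(C)(C)CCCC(C)=C | intermediate
5 | lithium 6,6,10-trimethyl-4-oxoundec-10-en-2-olate (racemic) | CC([O-])CC(=O)CC(C)(C)CCCC(C)=C.[Li+] | intermediate (not isolated)
6 | 6,6,10-trimethyl-4-oxoundec-10-en-2-yl methanesulfonate (racemic) | CC(OS(C)(=O)=O)CC(=O)CC(C)(C)CCCC(C)=C | intermediate (not isolated)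
7 | (E)-6,6,10-trimethylundeca-2,10-dien-4-one | C/C=C/C(=O)CC(C)(C)CCCC(C)=C | intermediate
8 | (2E,10E)-6,6,10-trimethyl-11-nitroundeca-2,10-dien-4-one | C/C=C/C(=O)CC(C)(C)CCC/C(C)=C/[N+](=O)[O-] | intermediate
9 | cross-conjugated dienamine of 8 with the catalyst (N on C6, double bonds C5=C6 and C7=C8; configuration of the catalyst not encoded in the SMILES of 9 and 10) | C/C=C/C(NC1CCCCC1NC(=S)Nc1cc(cc(c1)C(F)(F)F)C(F)(F)F)=C/C(C)(C)CCC/C(C)=C/[N+](=O)[O-] | intermediate (not isolated)
10 | monocyclic iminium nitronate (ring A closed, C5–C10 bond formed; drawn with the C5 configuration that leads to the trans fusion) | [O-][N+]([O-])=C[C@@]1(C)CCCC(C)(C)[C@@H]1C(=[NH+]C2CCCCC2NC(=S)Nc2cc(cc(c2)C(F)(F)F)C(F)(F)F)/C=C/C | intermediate (not isolated)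
11 | (5S,8R,9S,10S)-4,4,8,10-tetramethyl-9-nitro-trans-decalin-6-one: 5α-H, 8α-CH3, 9β-NO2, 10β-CH3 (C8/C9 epimers, if present, are carried on and converge in step 6) | O=C1C[C@@H](C)[C@H]([N+](=O)[O-])[C@@]2(C)CCCC(C)(C)[C@H]12 | intermediate
12 | 4,4,8α,10β-tetramethyl-9β-nitro-trans-decalin-6β-ol (5S,10S) | O[C@@H]1C[C@@H](C)[C@H]([N+](=O)[O-])[C@@]2(C)CCCC(C)(C)[C@H]12 | intermediate
13 | sodium nitronate of 12 (C9=N) | O[C@@H]1C[C@@H](C)C(=[N+]([O-])[O-])[C@@]2(C)CCCC(C)(C)[C@H]12.[Na+] | intermediate (not isolated)
14 | 6β-hydroxy-4,4,8α,10β-tetramethyl-trans-decalin-9-one (5S,10S) | O[C@@H]1C[C@@H](C)C(=O)[C@@]2(C)CCCC(C)(C)[C@H]12 | intermediate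
15 | 4,4,8α,10β-tetramethyl-9-methylene-trans-decalin-6β-ol | O[C@@H]1C[C@@H](C)C(=C)[C@@]2(C)CCCC(C)(C)[C@H]12 | intermediate
16 | spiro-oxirane on C9 (oxygen α, C11 β) of 4,4,8α,10β-tetramethyl-trans-decalin-6β-ol | O[C@@H]1C[C@@H](C)[C@]3(CO3)[C@@]2(C)CCCC(C)(C)[C@H]12 | intermediate
17 | lithium salt of the betaine: 9α-oxido, 9β-CH2CH2-S(+)Me2, 6β-oxido | [Li+].[O-][C@@H]1C[C@@H](C)[C@]([O-])(CC[S+](C)C)[C@@]2(C)CCCC(C)(C)[C@H]12 | intermediate (not isolated)
18 | 4,4,8α,10β-tetramethyl-9β-vinyl-trans-decalin-6β,9α-diol | O[C@@H]1C[C@@H](C)[C@](O)(C=C)[C@@]2(C)CCCC(C)(C)[C@H]12 | intermediate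
19 | 3-bromofuran-2(5H)-one | O=C1OCC=C1Br | starting material
20 | B-alkyl-9-BBN from 18 (boron on C12) | O[C@@H]1C[C@@H](C)[C@](O)(CCB3C4CCCC3CCC4)[C@@]2(C)CCCC(C)(C)[C@H]12 | intermediate (not isolated)
21 | 6β,9α-dihydroxylabd-13-en-16,15-olide | O[C@@H]1C[C@@H](C)[C@](O)(CCC2=CCOC2=O)[C@@]2(C)CCCC(C)(C)[C@H]12 | intermediate
22 | (5S,6R,8R,9R,10S)-6β-acetoxy-9α-hydroxylabd-13-en-16,15-olide | CC(=O)O[C@@H]1C[C@@H](C)[C@](O)(CCC2=CCOC2=O)[C@@]2(C)CCCC(C)(C)[C@H]12 | target

**Step count and risks**

Total step count: 11. Longest linear sequence: 11 steps (1 to 22); compounds 2 and 19 and all reagents are bought.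

Steps most likely to fail:

1. Step 4 (the step labelled as a proposed new method). The catalyst may turn over poorly at the congested C5–C10 bond, and face selectivity at C10 may be eroded if the nitroalkene isomerises between E and Z under the amine. Fallback with known chemistry, from 8 back to 11: compound 8 is silylated on the α' side (TBSOTf, Et3N, CH2Cl2, −78 °C) to the tert-butyldimethylsilyl dienol ether F1. Heating (toluene, BHT, 110 °C) should bring about the thermal intramolecular Diels–Alder reaction of the 2-silyloxydiene with the nitroalkene and give the racemic bicyclic silyl enol ether F2. Acid (p-TsOH, wet THF, 50 °C) should hydrolyse the enol ether and equilibrate C5 to the racemic nitro ketone F3 (11 and its mirror image). Preparative chromatography on a chiral stationary phase then gives 11, and the route continues at step 5.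

2. Step 9. The ylide may fail to open the neopentyl-type CH2 of the hindered spiro-oxirane, and the C6 alkoxide or a rearrangement of the epoxide to an aldehyde may compete. Fallback, from 15 back to 18: alkene 15 is dihydroxylated from the same α face (OsO4 cat., NMO, acetone/H2O) to the 6β,9α,11-triol F4. The primary alcohol is oxidised selectively (TEMPO, PhI(OAc)2, CH2Cl2) to the α-hydroxy aldehyde F5. Wittig methylenation (Ph3PCH3Br, KHMDS, THF, −78 → 0 °C) then gives 18.

3. Step 10. The base-sensitive α-bromobutenolide may decompose before transmetalation, with loss of the borane by protodeboronation. Fallback, from 18 back to 21: the same alkylborane 20 is made from 18 and coupled (PdCl2(dppf), K3PO4, DMF, 50 °C) with 3-bromo-2-(trimethylsilyl)furan F6 (from 3-bromofuran, LDA, then Me3SiCl) to give the 2-silylfuran F7. Peracetic acid (AcOOH, NaOAc, CH2Cl2, then Et3N) should oxidise the silyl-bearing furan carbon to the lactone carbonyl and so give the α-substituted butenolide 21.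

Further compounds
F1 | step 4 | tert-butyldimethylsilyl dienol ether of 8 (C5=C6–OTBS, C7=C8) | C/C=C/C(O[Si](C)(C)C(C)(C)C)=C/C(C)(C)CCC/C(C)=C/[N+](=O)[O-]
F2 | step 4 | racemic bicyclic silyl enol ether (C6=C7, 6-OTBS, 9-nitro; mixture of C5/C8/C9 epimers) | CC(C)(C)[Si](C)(C)OC1=CC(C)C([N+](=O)[O-])C2(C)CCCC(C)(C)C12
F3 | step 4 | racemic nitro ketone (11 and its mirror image; the mirror image is drawn) | O=C1C[C@H](C)[C@@H]([N+](=O)[O-])[C@]2(C)CCCC(C)(C)[C@@H]12
F4 | step 9 | 9β-(hydroxymethyl)-4,4,8α,10β-tetramethyl-trans-decalin-6β,9α-diol | O[C@@H]1C[C@@H](C)[C@](O)(CO)[C@@]2(C)CCCC(C)(C)[C@H]12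
F5 | step 9 | 6β,9α-dihydroxy-4,4,8α,10β-tetramethyl-trans-decalin-9β-carbaldehyde | O[C@@H]1C[C@@H](C)[C@](O)(C=O)[C@@]2(C)CCCC(C)(C)[C@H]12
F6 | step 10 | 3-bromo-2-(trimethylsilyl)furan | C[Si](C)(C)c1occc1Br
F7 | step 10 | 9β-[2-(2-trimethylsilylfuran-3-yl)ethyl]-4,4,8α,10β-tetramethyl-trans-decalin-6β,9α-diol | O[C@@H]1C[C@@H](C)[C@](O)(CCc3ccoc3[Si](C)(C)C)[C@@]2(C)CCCC(C)(C)[C@H]12
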